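**Retrosynthetic overview**
- End game: the target is reached from its 3-O-TBS, 4'-O-benzyl and side-chain O-benzyl derivative by removing the silyl ether and then the two benzyl ethers.
- Feature the route rests on: ring A (C4a–C5–C6–C7–C8–C8a) is a phloroglucinol fused to ring C at C4a–C8a, with its only carbon substituent on C6 between O5 and O7. This is the pattern left when a 2-substituted 1-alkoxy-1,3-bis(silyloxy)butadiene annulates onto the C5=C6 enone of a 2-aryl-3-oxy-2,3-dihydropyran-4-one. Disconnect C8–C8a and C4a–C5.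
- Ring C first, with both stereocentres: asymmetric hetero-Diels–Alder reaction of 4-(benzyloxy)benzaldehyde with Danishefsky's diene, trans α'-hydroxylation, silylation, α-bromination of the enone.
- Diene: rhodium-catalysed asymmetric arylation of methyl crotonate sets the benzylic centre; C-acetylation and two enol silylations follow.
- Ring order: C (step 1), then A (step 9); both aryl rings come in preformed.

Key step: step 9

Assumption: the facial sense of the two catalytic asymmetric steps (1 and 5) is taken from the usual models for Ti–BINOL and Rh–BINAP catalysis; the ligand antipode is the control element and the other antipode is used if the sign of rotation of 4 or 11 calls for it.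

**Route**

Step 1
Reactants: 1 4-(benzyloxy)benzaldehyde; 2 trans-1-methoxy-3-(trimethylsilyloxy)buta-1,3-diene
Product: 4 (2S)-2-[4-(benzyloxy)phenyl]-2,3-dihydro-4H-pyran-4-one, via Mukaiyama aldol silyl ether 3 (not isolated)
Conditions: (S)-BINOL (20 mol%), Ti(OiPr)4 (10 mol%), 4 Å MS, Et2O, −20 °C; then TFA, CH2Cl2, 0 °C
Reagents that add atoms: none
Why: Ti–BINOL-catalysed Mukaiyama aldol addition of the silyloxydiene to the aldehyde, then acid-induced cyclisation with loss of methanol (formal hetero-Diels–Alder reaction); the chiral titanium BINOLate shields one aldehyde face and so sets C2, (S)-BINOL being the antipode expected to give 2S.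

Step 2
Reactants: 4 (2S)-2-[4-(benzyloxy)phenyl]-2,3-dihydro-4H-pyran-4-one
Product: 6 (2R,3R)-2-[4-(benzyloxy)phenyl]-3-hydroxy-2,3-dihydro-4H-pyran-4-one, via sodium enolate 5 (not isolated)
Conditions: NaHMDS, THF, −78 °C; Davis oxaziridine, −78 °C; AcOH quench
Reagents that add atoms: (±)-trans-2-(phenylsulfonyl)-3-phenyloxaziridine, O=S(=O)(N1OC1c1ccccc1)c1ccccc1
Why: C3 is the only enolisable position, and the enolate should be hydroxylated by the N-sulfonyloxaziridine (Davis oxidation) on the face away from the C2 aryl group, which sets C3 trans to C2; the low temperature suppresses β-elimination of the ring oxygen.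

Step 3
Reactants: 6 (2R,3R)-2-[4-(benzyloxy)phenyl]-3-hydroxy-2,3-dihydro-4H-pyran-4-one
Product: 7 (2R,3R)-2-[4-(benzyloxy)phenyl]-3-(tert-butyldimethylsilyloxy)-2,3-dihydro-4H-pyran-4-one
Conditions: TBSOTf, 2,6-lutidine, CH2Cl2, −78 → 0 °C
Reagents that add atoms: tert-butyldimethylsilyl triflate, CC(C)(C)[Si](C)(C)OS(=O)(=O)C(F)(F)F
Why: Standard O-silylation of a secondary α-hydroxy ketone with a silyl triflate and a hindered base, which leaves C3 configurationally intact.

Step 4
Reactants: 7 (2R,3R)-2-[4-(benzyloxy)phenyl]-3-(tert-butyldimethylsilyloxy)-2,3-dihydro-4H-pyran-4-one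
Product: 8 (2R,3R)-5-bromo-2-[4-(benzyloxy)phenyl]-3-(tert-butyldimethylsilyloxy)-2,3-dihydro-4H-pyran-4-one
Conditions: NBS, CH2Cl2, 0 °C → rt
Reagents that add atoms: N-bromosuccinimide, O=C1CCC(=O)N1Br
Why: Electrophilic α-halogenation of a vinylogous ester: bromine adds to the enol-ether carbon C5 and H-5 is lost, and this position is far more nucleophilic than the benzyloxyarene.

Step 5
Reactants: 9 methyl (E)-but-2-enoate; 10 4-(benzyloxy)phenylboronic acid
Product: 11 methyl (3S)-3-[4-(benzyloxy)phenyl]butanoate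
Conditions: Rh(acac)(C2H4)2 (3 mol%), (R)-BINAP, dioxane–H2O 10:1, 100 °C
Reagents that add atoms: none
Why: Rhodium/BINAP-catalysed asymmetric 1,4-addition of an arylboronic acid to an (E)-enoate (Hayashi–Miyaura reaction); insertion of the enoate into the BINAP–Rh–aryl bond on one enantioface sets the benzylic centre, (R)-BINAP being the antipode expected to give S, and any minor enantiomer would later become a separable diastereomer of 19.

Step 6
Reactants: 11 methyl (3S)-3-[4-(benzyloxy)phenyl]butanoate
Product: 13 methyl (3S)-2-acetyl-3-[4-(benzyloxy)phenyl]butanoate (both C2 epimers), via lithium enolate 12 (not isolated)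
Conditions: LDA, THF, −78 °C; MeC(O)N(OMe)Me, −78 → 0 °C; AcOH quench
Reagents that add atoms: N-methoxy-N-methylacetamide, CC(=O)N(C)OC
Why: Crossed Claisen acylation of the lithium ester enolate by a Weinreb amide, whose chelated tetrahedral adduct prevents proton transfer to unreacted enolate; the new α-centre is erased in step 8 and the benzylic centre is not enolisable.

Step 7
Reactants: 13 methyl (3S)-2-acetyl-3-[4-(benzyloxy)phenyl]butanoate
Product: 14 methyl 2-{(1R)-1-[4-(benzyloxy)phenyl]ethyl}-3-(trimethylsilyloxy)but-2-enoate (E/Z mixture)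
Conditions: TMSCl, Et3N, toluene, 20 → 50 °C
Reagents that add atoms: chlorotrimethylsilane, C[Si](C)(C)Cl
Why: O-Silylation of the β-keto ester enol under soft enolisation gives the conjugated 3-silyloxy enoate, the standard first stage towards a bis(silyloxy)diene (the descriptor changes to R only because the CIP priorities change).

Step 8
Reactants: 14 methyl 2-{(1R)-1-[4-(benzyloxy)phenyl]ethyl}-3-(trimethylsilyloxy)but-2-enoate
Product: 16 1-methoxy-1,3-bis(trimethylsilyloxy)-2-{(1R)-1-[4-(benzyloxy)phenyl]ethyl}buta-1,3-diene, via lithium dienolate 15 (not isolated)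
Conditions: LDA, THF, −78 °C; TMSCl, −78 → 20 °C; used crude
Reagents that add atoms: chlorotrimethylsilane, C[Si](C)(C)Cl
Why: Vinylogous (γ-methyl) deprotonation of the silyloxy enoate and O-silylation of the dienolate at the ester oxygen, the standard second stage for 1-alkoxy-1,3-bis(silyloxy)dienes; the benzylic C–H is not in conjugation with the carbonyl and should be left alone.

Step 9
Reactants: 8 (2R,3R)-5-bromo-2-[4-(benzyloxy)phenyl]-3-(tert-butyldimethylsilyloxy)-2,3-dihydro-4H-pyran-4-one; 16 1-methoxy-1,3-bis(trimethylsilyloxy)-2-{(1R)-1-[4-(benzyloxy)phenyl]ethyl}buta-1,3-diene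
Product: 19 (2R,3R)-2-[4-(benzyloxy)phenyl]-6-{(1R)-1-[4-(benzyloxy)phenyl]ethyl}-3-(tert-butyldimethylsilyloxy)-5,7-dihydroxychroman-4-one, via cis-fused bromo cycloadduct 17 (not isolated), via 5,7-bis(trimethylsilyl) ether 18 (not isolated)
Conditions: 16 (2.5 equiv), PhMe, 100 °C, sealed tube; concentrate; TMSOTf (1.2 equiv), 2,6-lutidine, CH2Cl2, −40 → 0 °C; 1 M HCl, THF, 0 °C
Reagents that add atoms: none
Why: Proposed new method: the CH2 terminus of 16 (largest HOMO coefficient) should bond to C6 of 8 (the enone β-carbon, later C8a) and the ketene-acetal carbon to the brominated C5 (later C4a), in one asynchronous [4+2] step or as conjugate addition followed by closure of the bromo enolate onto the dioxocarbenium carbon, to give the cis-fused adduct 17; the closest known reactions are the cycloaddition–aromatisations of 1-alkoxy-1,3-bis(silyloxy)dienes with haloquinones, α-halo enones and 3-acceptor chromones, and the new element is a plain α-bromo vinylogous ester as the 2π partner. Ring A closes as a six-membered carbocycle by this intermolecular [4+2] annulation onto the C5=C6 bond of ring C (in the stepwise variant the second bond forms by 6-(enolexo)-exo-trig attack). Because Br on C4a and H on C8a are cis and H-8a is not acidic, an anti E2 loss of HBr is not available; TMSOTf therefore ionises the mixed ketal at C5 (methoxide leaves as MeOSiMe3), 2,6-lutidine removes H-8, and the resulting 5,7-bis(silyloxy)cyclohexa-1,3-diene, a tertiary and doubly allylic bromide, should ionise to an arenium ion that loses H-8a to give 18, whose aryl silyl ethers are cleaved by dilute acid. No new stereocentre survives, since C4a, C5 and C8a of 17 all become sp2, and C2, C3 and the benzylic centre are spectators (C3–H, the only enolisable one, is hindered and the triflate stage is kept at or below 0 °C). The step needs regiocontrol, which the matched polarisation of diene and enone and the position of bromine secure, the 1-arylethyl group on the central diene carbon being able to end only at C6; it also needs ring formation to outrun conjugate addition with β-elimination of the ring oxygen, for which Lewis-acid-free thermal conditions and excess diene are chosen.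

Step 10
Reactants: 19 (2R,3R)-2-[4-(benzyloxy)phenyl]-6-{(1R)-1-[4-(benzyloxy)phenyl]ethyl}-3-(tert-butyldimethylsilyloxy)-5,7-dihydroxychroman-4-one
Product: 20 (2R,3R)-2-[4-(benzyloxy)phenyl]-6-{(1R)-1-[4-(benzyloxy)phenyl]ethyl}-3,5,7-trihydroxychroman-4-one
Conditions: HF·pyridine, pyridine–THF, 0 °C → rt
Reagents that add atoms: none
Why: Fluoride cleavage of the secondary silyl ether under buffered acidic conditions, which avoids the base-induced ring opening and C2/C3 epimerisation that dihydroflavonols are prone to; benzyl ethers and phenols are inert.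

Step 11
Reactants: 20 (2R,3R)-2-[4-(benzyloxy)phenyl]-6-{(1R)-1-[4-(benzyloxy)phenyl]ethyl}-3,5,7-trihydroxychroman-4-one
Product: 21 (2R,3R)-3,5,7-trihydroxy-2-(4-hydroxyphenyl)-6-[(1R)-1-(4-hydroxyphenyl)ethyl]chroman-4-one
Conditions: H2 (1 atm), 10% Pd/C, EtOAc–MeOH, rt
Reagents that add atoms: none
Why: Palladium-catalysed hydrogenolysis of the two aryl benzyl ethers; the hydrogen-bonded aryl ketone, the C2–O1 bond and the diarylmethine C–H should be slow to react at 1 atm and rt, so all three stereocentres are kept.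

**Compound list**
1 | 4-(benzyloxy)benzaldehyde | O=Cc1ccc(OCc2ccccc2)cc1 | starting material
2 | trans-1-methoxy-3-(trimethylsilyloxy)buta-1,3-diene (Danishefsky's diene) | CO/C=C/C(=C)O[Si](C)(C)C | starting material
3 | (1E,5S)-5-[4-(benzyloxy)phenyl]-1-methoxy-5-(trimethylsilyloxy)pent-1-en-3-one (Mukaiyama aldol silyl ether, not isolated) | CO/C=C/C(=O)C[C@H](O[Si](C)(C)C)c1ccc(OCc2ccccc2)cc1 | intermediate
4 | (2S)-2-[4-(benzyloxy)phenyl]-2,3-dihydro-4H-pyran-4-one | O=C1C[C@@H](c2ccc(OCc3ccccc3)cc2)OC=C1 | intermediate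
5 | sodium (2S)-2-[4-(benzyloxy)phenyl]-2H-pyran-4-olate (C3 enolate of 4, not isolated) | [Na+].[O-]C1=C[C@@H](c2ccc(OCc3ccccc3)cc2)OC=C1 | intermediate
6 | (2R,3R)-2-[4-(benzyloxy)phenyl]-3-hydroxy-2,3-dihydro-4H-pyran-4-one (2,3-trans) | C1=CC(=O)[C@H](O)[C@@H](c2ccc(OCc3ccccc3)cc2)O1 | intermediate
7 | (2R,3R)-2-[4-(benzyloxy)phenyl]-3-(tert-butyldimethylsilyloxy)-2,3-dihydro-4H-pyran-4-one | C1=CC(=O)[C@H](O[Si](C)(C)C(C)(C)C)[C@@H](c2ccc(OCc3ccccc3)cc2)O1 | intermediate
8 | (2R,3R)-5-bromo-2-[4-(benzyloxy)phenyl]-3-(tert-butyldimethylsilyloxy)-2,3-dihydro-4H-pyran-4-one | C1=C(Br)C(=O)[C@H](O[Si](C)(C)C(C)(C)C)[C@@H](c2ccc(OCc3ccccc3)cc2)O1 | intermediate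
9 | methyl (E)-but-2-enoate (methyl crotonate) | C/C=C/C(=O)OC | starting material
10 | 4-(benzyloxy)phenylboronic acid | OB(O)c1ccc(OCc2ccccc2)cc1 | starting material
11 | methyl (3S)-3-[4-(benzyloxy)phenyl]butanoate | C[C@H](c1ccc(OCc2ccccc2)cc1)CC(=O)OC | intermediate
12 | lithium enolate of 11 (3S, enolate geometry undefined, not isolated) | C[C@H](c1ccc(OCc2ccccc2)cc1)C=C(OC)[O-].[Li+] | intermediate
13 | methyl (3S)-2-acetyl-3-[4-(benzyloxy)phenyl]butanoate (both C2 epimers) | C[C@H](c1ccc(OCc2ccccc2)cc1)C(C(C)=O)C(=O)OC | intermediate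
14 | methyl 2-{(1R)-1-[4-(benzyloxy)phenyl]ethyl}-3-(trimethylsilyloxy)but-2-enoate (E/Z mixture) | C[C@H](c1ccc(OCc2ccccc2)cc1)C(C(=O)OC)=C(C)O[Si](C)(C)C | intermediate
15 | lithium dienolate of 14 (1R, not isolated) | C[C@H](c1ccc(OCc2ccccc2)cc1)C(=C(OC)[O-])C(=C)O[Si](C)(C)C.[Li+] | intermediate
16 | 1-methoxy-1,3-bis(trimethylsilyloxy)-2-{(1R)-1-[4-(benzyloxy)phenyl]ethyl}buta-1,3-diene (ketene-acetal geometry undefined) | C[C@H](c1ccc(OCc2ccccc2)cc1)C(=C(OC)O[Si](C)(C)C)C(=C)O[Si](C)(C)C | intermediate
17 | (2R,3R)-4a-bromo-2-[4-(benzyloxy)phenyl]-6-{(1R)-1-[4-(benzyloxy)phenyl]ethyl}-3-(tert-butyldimethylsilyloxy)-5-methoxy-5,7-bis(trimethylsilyloxy)-2,3,4a,5,8,8a-hexahydro-4H-chromen-4-one (cis ring fusion, mixture at C4a, C5 and C8a, not isolated) | C[C@H](c1ccc(OCc2ccccc2)cc1)C1=C(O[Si](C)(C)C)CC2O[C@H](c3ccc(OCc4ccccc4)cc3)[C@@H](O[Si](C)(C)C(C)(C)C)C(=O)C2(Br)C1(OC)O[Si](C)(C)C | intermediate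
18 | (2R,3R)-2-[4-(benzyloxy)phenyl]-6-{(1R)-1-[4-(benzyloxy)phenyl]ethyl}-3-(tert-butyldimethylsilyloxy)-5,7-bis(trimethylsilyloxy)chroman-4-one (not isolated) | C[C@H](c1ccc(OCc2ccccc2)cc1)c1c(O[Si](C)(C)C)cc2c(c1O[Si](C)(C)C)C(=O)[C@H](O[Si](C)(C)C(C)(C)C)[C@@H](c1ccc(OCc3ccccc3)cc1)O2 | intermediate
19 | (2R,3R)-2-[4-(benzyloxy)phenyl]-6-{(1R)-1-[4-(benzyloxy)phenyl]ethyl}-3-(tert-butyldimethylsilyloxy)-5,7-dihydroxychroman-4-one | C[C@H](c1ccc(OCc2ccccc2)cc1)c1c(O)cc2c(c1O)C(=O)[C@H](O[Si](C)(C)C(C)(C)C)[C@@H](c1ccc(OCc3ccccc3)cc1)O2 | intermediate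
20 | (2R,3R)-2-[4-(benzyloxy)phenyl]-6-{(1R)-1-[4-(benzyloxy)phenyl]ethyl}-3,5,7-trihydroxychroman-4-one | C[C@H](c1ccc(OCc2ccccc2)cc1)c1c(O)cc2c(c1O)C(=O)[C@H](O)[C@@H](c1ccc(OCc3ccccc3)cc1)O2 | intermediate
21 | (2R,3R)-3,5,7-trihydroxy-2-(4-hydroxyphenyl)-6-[(1R)-1-(4-hydroxyphenyl)ethyl]chroman-4-one | C[C@H](c1ccc(O)cc1)c1c(O)cc2c(c1O)C(=O)[C@H](O)[C@@H](c1ccc(O)cc1)O2 | target

**Step count**
Total: 11 steps. Longest linear sequence: 7 steps (1 → 2 → 3 → 4 → 9 → 10 → 11, or 5 → 6 → 7 → 8 → 9 → 10 → 11).

**Steps most likely to fail**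

1. Step 9 (Proposed new method). The bromo vinylogous ester may be too weak a 2π partner, so that thermal decomposition or silyl transfer of the diene wins. Conjugate addition followed by β-elimination of the ring oxygen may open ring C. Loss of the syn-disposed HBr may stall at the cyclohexadiene stage. The fallback builds the same two bonds stepwise with known reaction types; it sets out from 7 and 16 and comes back at 19. Compound 7 is activated with TMSOTf in CH2Cl2 at −78 °C and the CH2 terminus of 16 adds to C6 (Mukaiyama–Michael addition, known for these dienes with silyl-triflate-activated chromones and dihydropyranones). Aqueous acid work-up should give methyl (3S)-3-[4-(benzyloxy)phenyl]-2-{2-[(5R,6R)-6-[4-(benzyloxy)phenyl]-5-(tert-butyldimethylsilyloxy)-4-oxooxan-2-yl]acetyl}butanoate F1. Potassium tert-butoxide in THF at 0 °C then closes ring A by intramolecular Claisen (Dieckmann-type) acylation of the ring-ketone enolate by the methyl ester, giving (2R,3R)-2-[4-(benzyloxy)phenyl]-6-{(1S)-1-[4-(benzyloxy)phenyl]ethyl}-3-(tert-butyldimethylsilyloxy)hexahydrochromene-4,5,7-trione F2. Dehydrogenation of this 2-acylcyclohexane-1,3-dione with DDQ in dioxane at rt aromatises ring A and returns 19.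

2. Step 2. The C3 enolate may undergo β-elimination of the ring oxygen (ring opening to a dienone), or may add to the sulfonimine by-product. The fallback avoids an enolate; it sets out from 4 and comes back at 6. Manganese(III) acetate in benzene at reflux (radical α'-acetoxylation, known to be trans-selective on 2-substituted 2,3-dihydropyran-4-ones) should give (2R,3R)-3-acetoxy-2-[4-(benzyloxy)phenyl]-2,3-dihydro-4H-pyran-4-one F3. Catalytic K2CO3 in MeOH at 0 °C then methanolyses the acetate to 6.

3. Step 6. Acylation of the hindered α-branched enolate may be incomplete through proton transfer to the enolate or early collapse of the tetrahedral adduct. The fallback replaces acylation by aldol addition and oxidation; it sets out from 11 and comes back at 13. The lithium enolate of 11 (LDA, THF, −78 °C) is trapped with acetaldehyde to give methyl (3S)-3-[4-(benzyloxy)phenyl]-2-(1-hydroxyethyl)butanoate F4 as a diastereomer mixture. Dess–Martin periodinane in CH2Cl2 then oxidises the secondary alcohol to 13.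

**Further compounds**
F1 | step 9 | methyl (3S)-3-[4-(benzyloxy)phenyl]-2-{2-[(5R,6R)-6-[4-(benzyloxy)phenyl]-5-(tert-butyldimethylsilyloxy)-4-oxooxan-2-yl]acetyl}butanoate (epimers at oxane C2 and butanoate C2) | C[C@H](c1ccc(OCc2ccccc2)cc1)C(C(=O)OC)C(=O)CC1CC(=O)[C@H](O[Si](C)(C)C(C)(C)C)[C@@H](c2ccc(OCc3ccccc3)cc2)O1
F2 | step 9 | (2R,3R)-2-[4-(benzyloxy)phenyl]-6-{(1S)-1-[4-(benzyloxy)phenyl]ethyl}-3-(tert-butyldimethylsilyloxy)-2,3,4a,8a-tetrahydro-4H-chromene-4,5,7(6H,8H)-trione (keto form drawn, mixture at C4a, C6 and C8a) | C[C@H](c1ccc(OCc2ccccc2)cc1)C1C(=O)CC2O[C@H](c3ccc(OCc4ccccc4)cc3)[C@@H](O[Si](C)(C)C(C)(C)C)C(=O)C2C1=O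
F3 | step 2 | (2R,3R)-3-acetoxy-2-[4-(benzyloxy)phenyl]-2,3-dihydro-4H-pyran-4-one | C1=CC(=O)[C@H](OC(C)=O)[C@@H](c2ccc(OCc3ccccc3)cc2)O1
F4 | step 6 | methyl (3S)-3-[4-(benzyloxy)phenyl]-2-(1-hydroxyethyl)butanoate (diastereomer mixture) | C[C@H](c1ccc(OCc2ccccc2)cc1)C(C(C)O)C(=O)OC
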